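The closed, stirred vessel held Q in solution under Z at constant pressure, with no J dissolved at the start.

    Z ⇌ J, rate k1*(csat - [J]) (k1 = 1.52 h⁻¹, csat = 3.2 mM)
    Q + J → QJ (k2 = 16.2 M⁻¹ h⁻¹)
    2 J → G (k3 = 524 M⁻¹ h⁻¹)

Q 13 mM; Z 3.2 mM (held); time 10 h

- zeta: doubling the transfer coefficient of step 1, all else as stated
- theta: doubling the saturation concentration of Z, all else as stated

* amount of QJ at 10 h, in percent of the Q charged
* the change that raises the amount of QJ at 10 h, in percent of the Q charged most ("none" if none brings more than 2 percentage points) (zeta / theta / none)
* amount of QJ at 10 h, in percent of the Q charged, after zeta

- a step written with two of one species runs at k times the square of its concentration and takes two of it each time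
- at the start none of J is dissolved
- run time (flask): 10 h

**Fast rung.** In the flask I set the supply of J from the gas equal to its two losses, with Q as charged, and this gave a steady level of 1.48 mM. A departure from that level died away in 0.207 h, far shorter than the 10 h run, so I took J in the flask as steady from then on.

**Middle rung.** I followed one dissolved J molecule in the flask: it met Q at 0.211 h⁻¹, met another J at 1.55 h⁻¹ and went back to the gas at 1.52 h⁻¹, so its fork favoured G over QJ, and its chance of ending in QJ was 6.43%.

**Slow rung.** Q in the flask therefore saw a steady J and fell in a pseudo-first-order way, and I carried its capture constant, the rate constant of step 2 times the steady level of J, 0.0240 h⁻¹. The life of Q, 41.7 h, was longer than the run, so I expected a partial conversion, one minus the exponential of constant times time, 21.3%. Repeating the level gave J at 1.87 mM under zeta and 2.33 mM under theta, hence QJ at 26.1% and 31.5%, gains of 4.8 percentage points and 10 points, so I chose theta.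

The forecast gave 21%, 25.8% after zeta and theta as the best change, holding that under zeta “the squared loss absorbs much of the gain”.

**The result.** The flask gave 20.9%, and 25.8% after zeta; zeta gained 4.9 points and theta 10 points, which made theta the better change.

**Later reading.** In the flask J read 1.47 mM after 1.00 h and 1.49 mM after 10.0 h, beside my level of 1.48 mM, and the capture constant 0.0240 h⁻¹ had given 21.3% against the 20.9% found. I put the same constant on the neighbouring flask, the same charge read at 40 h, where J read 1.52 mM, and it gave 61.7% of the Q charged as QJ. That neighbouring flask held 62.1% as QJ, with 37.9% of its Q still unbound.

(All constants were set for the occasion; no experiment stands behind them.)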